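**Plan**

1. Atom labels follow the target and are kept for every intermediate: C1 ketone, C2, C3 carbinol, C4(C15)=C5, C6 lactone carbinol, C7, C8 tiglate carbinol, C9, C10 (C14), C11=C13, C12 lactone carbonyl. The enabling feature is the γ,δ-unsaturated β-oxygenated ketone C1(=O)–C2–C3(O)–C4=C5 inside the ten-membered ring, a Claisen retron in which C2 was an enol-ether methylene and C5 an allylic ether carbon.
2. Retrosynthesis: remove the C8 tiglate and open the O6–C12 lactone to the C12 alcohol. Cut C2–C3 (retro-Claisen) to the 2-methyleneoxocane O–C1–C10–C9–C8–C7–C6–C5 carrying an (E)-C4=C3 enol ether on C5. Then cut C1=C2 (methylenation), O5–C1 (lactonisation), C4–C5 (vinylzinc plus aldehyde), C7–C11 (cuprate), C6–O (enolate oxidation) and C9=C10 (olefination, osmylation).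
3. Forward ring order: γ-butyrolactone template from the chiral pool → dioxolane on C9/C10 → butenolide for C7 and C6 → template lactone opened → eight-membered lactone → oxocane enol ether → ten-membered carbocycle by two-carbon ring expansion → α-methylene-γ-lactone last.
4. Stereochemistry: C8 from (S)-5-(hydroxymethyl)oxolan-2-one; C9 and C10 by osmylation of a Z-enoate anti to the allylic oxygen; C7 and C6 by trans,trans addition on the butenolide; C5 by chelation-controlled vinylzinc addition; C3 and the cis C4=C5 bond by chirality transfer from C5 through the chair Claisen transition state.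

Key step: step 19

Remark: alkynyl ether 29 is assumed to survive long enough below 0 °C for immediate use, since benzyl-type alkynyl ethers rearrange on warming.

**Route**

Step 1
Reactants: 1 (S)-5-(hydroxymethyl)oxolan-2-one
Product: 2 (S)-5-oxooxolane-2-carbaldehyde
Conditions: Dess–Martin periodinane, CH2Cl2, 0 °C → rt; used crude
Reagents that add atoms: none
Why: Dess–Martin oxidation of the primary alcohol should stop at the aldehyde without touching the C8 stereocentre, and the hydration-prone product is taken on at once.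

Step 2
Reactants: 2 (S)-5-oxooxolane-2-carbaldehyde
Product: 3 methyl (Z)-2-methyl-3-[(2S)-5-oxooxolan-2-yl]prop-2-enoate
Conditions: (CF3CH2O)2P(O)CH(CH3)CO2CH3, KN(SiMe3)2, 18-crown-6, THF, −78 °C
Reagents that add atoms: methyl 2-[bis(2,2,2-trifluoroethoxy)phosphoryl]propanoate, COC(=O)C(C)P(=O)(OCC(F)(F)F)OCC(F)(F)F
Why: The Still–Gennari olefination should give the Z trisubstituted enoate (C8 cis to the ester) under kinetic control at a temperature where the α-oxygenated aldehyde does not epimerise.

Step 3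
Reactants: 3 methyl (Z)-2-methyl-3-[(2S)-5-oxooxolan-2-yl]prop-2-enoate
Product: 4 methyl (2S,3S)-2,3-dihydroxy-2-methyl-3-[(2S)-5-oxooxolan-2-yl]propanoate
Conditions: OsO4 (cat.), N-methylmorpholine N-oxide, acetone/H2O, 0 °C → rt
Reagents that add atoms: osmium tetroxide, O=[Os](=O)(=O)=O; N-methylmorpholine N-oxide, C[N+]1([O-])CCOCC1; water, O
Why: Catalytic syn dihydroxylation (Upjohn) of the Z-enoate, whose allylic 1,3-strain holds C8–H in the alkene plane, should occur anti to the allylic lactone oxygen (Kishi's empirical rule) and so set C9 anti to O8 and C10 by syn addition.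

Step 4
Reactants: 4 methyl (2S,3S)-2,3-dihydroxy-2-methyl-3-[(2S)-5-oxooxolan-2-yl]propanoate
Product: 5 methyl (4S,5S)-2,2,4-trimethyl-5-[(2S)-5-oxooxolan-2-yl]-1,3-dioxolane-4-carboxylate
Conditions: (CH3O)2C(CH3)2, pyridinium p-toluenesulfonate (cat.), CH2Cl2, rt
Reagents that add atoms: 2,2-dimethoxypropane, COC(C)(C)OC
Why: Acid-catalysed transketalisation ties the C9/C10 diol into an isopropylidene ketal, which blocks both hydroxyls before any lactone migration can start.

Step 5
Reactants: 5 methyl (4S,5S)-2,2,4-trimethyl-5-[(2S)-5-oxooxolan-2-yl]-1,3-dioxolane-4-carboxylate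
Product: 9 butenolide methyl (4S,5S)-2,2,4-trimethyl-5-[(2S)-5-oxo-2,5-dihydrofuran-2-yl]-1,3-dioxolane-4-carboxylate, via lithium enolate 6 (not isolated), via C6 phenylselenide 7 (not isolated), via selenoxide 8 (not isolated)
Conditions: LiN(SiMe3)2, THF, −78 °C; PhSeBr; then 30% H2O2, pyridine, CH2Cl2, 0 °C
Reagents that add atoms: none
Why: Selenenylation of the lactone enolate followed by selenoxide syn elimination towards C7 should install the C6=C7 butenolide double bond, the C1 ester having no α-hydrogen and C8 staying untouched.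

Step 6
Reactants: 10 2-bromoprop-2-en-1-ol
Product: 11 [(2-bromoprop-2-en-1-yl)oxy]tri(propan-2-yl)silane
Conditions: i-Pr3SiCl, imidazole, DMF, rt
Reagents that add atoms: chlorotri(propan-2-yl)silane, CC(C)[Si](Cl)(C(C)C)C(C)C
Why: Standard silylation of a primary alcohol, the bulky triisopropylsilyl group being chosen to slow oxygen-to-carbon silyl migration in the derived vinyllithium and to outlast the other silyl ethers later.

Step 7
Reactants: 11 [(2-bromoprop-2-en-1-yl)oxy]tri(propan-2-yl)silane; 9 butenolide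
Product: 14 methyl (4S,5S)-2,2,4-trimethyl-5-[(2S,3R)-5-oxo-3-{3-[(triisopropylsilyl)oxy]prop-1-en-2-yl}oxolan-2-yl]-1,3-dioxolane-4-carboxylate, via vinyllithium 12 (not isolated), via lithium divinylcuprate 13 (not isolated)
Conditions: 11 (2.2 equiv), t-BuLi (4.4 equiv), Et2O, −78 °C; CuI (1.1 equiv), −78 → −40 °C; 9, THF, −78 °C; aq. NH4Cl
Reagents that add atoms: none
Why: Conjugate addition of the Gilman cuprate to the butenolide should take place on the face opposite the bulky C8 dioxolanyl group, which sets C7 trans to C8.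

Step 8
Reactants: 14 C7-substituted lactone
Product: 16 α-hydroxy lactone (14 with OH at C6 and trans to the C7 substituent), via potassium enolate 15 (not isolated)
Conditions: KN(SiMe3)2, THF, −78 °C; 2-(benzenesulfonyl)-3-phenyloxaziridine; AcOH quench
Reagents that add atoms: 2-(benzenesulfonyl)-3-phenyloxaziridine, O=S(=O)(c1ccccc1)N1OC1c1ccccc1
Why: Davis hydroxylation of the lactone enolate should deliver oxygen to the face anti to the adjacent C7 substituent, which gives the 6,7-trans α-hydroxy lactone.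

Step 9
Reactants: 16 α-hydroxy lactone
Product: 17 C6 tert-butyldimethylsilyl ether of 16
Conditions: t-BuMe2SiOTf, 2,6-lutidine, CH2Cl2, −78 → 0 °C
Reagents that add atoms: tert-butyldimethylsilyl trifluoromethanesulfonate, CC(C)(C)[Si](C)(C)OS(=O)(=O)C(F)(F)F
Why: Silyl triflate silylation protects the hindered C6 hydroxyl as an ether that survives every step up to the late fluoride deprotection.

Step 10
Reactants: 17 C6 silyl ether lactone
Product: 19 C5 N-methoxy-N-methylamide in which O8 is lactonised onto C1 (γ-lactone cis-fused to the C9/C10 acetonide), via hydroxy ester 18 (not isolated)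
Conditions: CH3NH(OCH3)·HCl, AlMe3, CH2Cl2, 0 °C → rt; aq. KNaC4H4O6
Reagents that add atoms: N,O-dimethylhydroxylamine hydrochloride, CNOC.Cl
Why: Weinreb aminolysis by the aluminium amide opens the template lactone at C5, and the freed C8 alkoxide, which sits cis to the C1 ester on the dioxolane, should close onto it (translactonisation), so that O8 is parked on C1 and any uncyclised 18 converges in step 11.

Step 11
Reactants: 19 Weinreb amide γ-lactone
Product: 22 C8 triethylsilyl ether C1 carboxylic acid, via lithium carboxylate 20 (not isolated), via bis(triethylsilyl) derivative 21 (not isolated)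
Conditions: LiOH, THF/H2O, 0 °C; concentrate; Et3SiCl, imidazole, DMF, 0 °C → rt; K2CO3, CH3OH/H2O, 0 °C; pH 5 buffer
Reagents that add atoms: lithium hydroxide, [Li+].[OH-]; chlorotriethylsilane, CC[Si](Cl)(CC)CC
Why: Saponification of the γ-lactone, silylation of the hydroxy carboxylate salt (which cannot relactonise) and methanolysis of the labile silyl ester should leave O8 as its triethylsilyl ether and C1 as the free acid.

Step 12
Reactants: 22 C8 silyl ether acid
Product: 23 allyl ester of 22
Conditions: CH2=CHCH2Br, K2CO3, DMF, rt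
Reagents that add atoms: allyl bromide, C=CCBr
Why: Carboxylate O-alkylation gives an allyl ester that tolerates hydride and organozinc reagents and can later be cleaved at the allyl carbon without attack on the hindered C1 carbonyl.

Step 13
Reactants: 23 allyl ester Weinreb amide
Product: 24 C5 aldehyde (α-silyloxy aldehyde)
Conditions: i-Bu2AlH, THF, −78 °C; aq. KNaC4H4O6
Reagents that add atoms: none
Why: Hydride reduction of the Weinreb amide stops at the chelated hemiaminal, which releases the aldehyde on work-up while the hindered allyl ester is left alone at −78 °C.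

Step 14
Reactants: 25 (4-methoxyphenyl)methanol
Product: 29 1-methoxy-4-[(prop-1-yn-1-yloxy)methyl]benzene, via potassium alkoxide 26 (not isolated), via dichlorovinyl ether 27 (not isolated), via lithium alkynide 28 (not isolated)
Conditions: KH, THF, 0 °C; Cl2C=CHCl, rt; n-BuLi (2.3 equiv), −78 → −40 °C; CH3I, DMPU, −78 → 0 °C; kept cold
Reagents that add atoms: trichloroethylene, ClC=C(Cl)Cl; iodomethane, CI
Why: Addition of the alkoxide to dichloroacetylene formed from trichloroethylene, then elimination and chlorine–lithium exchange with n-BuLi and methylation of the lithium alkoxyacetylide, is the established one-pot synthesis of 1-alkoxypropynes.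

Step 15
Reactants: 29 1-methoxy-4-[(prop-1-yn-1-yloxy)methyl]benzene; 24 C5 aldehyde
Product: 32 C5 carbinol carrying the (E)-C4(CH3)=C3H–O-(4-methoxybenzyl) enol ether (C5–OH syn to C6–OSi), via vinylborane 30 (not isolated), via vinylzinc 31 (not isolated)
Conditions: 29, (c-C6H11)2BH, toluene, 0 °C; Et2Zn, −78 °C; 24, EtZnCl (from Et2Zn and ZnCl2), −78 → −20 °C; aq. NH4Cl
Reagents that add atoms: none
Why: Syn hydroboration puts boron on C4 trans to the ether oxygen, boron-to-zinc exchange keeps that geometry (hence the E enol ether), and the alkylzinc halide chelates the aldehyde oxygen and the C6 silyloxy oxygen so that the vinylzinc attacks the Cram-chelate face anti to C7 (chelation-controlled organozinc addition), which sets C5.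

Step 16
Reactants: 32 C5 carbinol allyl ester
Product: 33 seco acid (C1 CO2H, C5 OH), handled as its morpholinium salt
Conditions: Pd(PPh3)4 (cat.), morpholine, THF, rt
Reagents that add atoms: none
Why: Zerovalent palladium ionises the allyl ester (Tsuji–Trost deallylation) and morpholine captures the allyl group, which frees the acid under basic conditions that spare the acid-labile γ-hydroxy enol ether.

Step 17
Reactants: 33 seco acid
Product: 34 eight-membered lactone (O5–C1), C9/C10 acetonide, C8 OSiEt3, C6 OSiMe2t-Bu, C5 (E)-enol ether side chain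
Conditions: 2-methyl-6-nitrobenzoic anhydride, 4-(dimethylamino)pyridine, Et3N, toluene, rt → 40 °C, slow addition at high dilution
Reagents that add atoms: none
Why: Shiina lactonisation activates the C1 carboxyl under basic nucleophilic catalysis at high dilution, and the cis-fused acetonide and the substituents along C6–C10 should favour the folded conformer needed to close the eight-membered ring.

Step 18
Reactants: 34 eight-membered lactone
Product: 35 2-methyleneoxocane (C1=C2 exocyclic enol ether; ring O–C1–C10–C9–C8–C7–C6–C5)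
Conditions: Cp2TiMe2, toluene/THF, 65 °C, dark
Reagents that add atoms: dimethyltitanocene, [CH3-].[CH3-].[Ti+4].c1cc[cH-]c1.c1cc[cH-]c1
Why: Petasis methylenation converts the lactone carbonyl into the exocyclic enol ether by carbonyl–titanium methylidene metathesis under non-acidic conditions that both enol ethers and all silyl ethers tolerate.

Step 19
Reactants: 35 2-methyleneoxocane
Product: 36 cyclodec-4-en-1-one (C1 ketone, C3 O-(4-methoxybenzyl), cis C4=C5, C6 OSiMe2t-Bu, C8 OSiEt3, C9/C10 acetonide, C7 side chain unchanged)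
Conditions: degassed toluene, Et3N (trace), 120 °C, sealed tube, base-washed glass
Reagents that add atoms: none
Why: On heating, the allyl vinyl ether C2=C1–O–C5–C4=C3 should undergo a concerted suprafacial [3,3]-sigmatropic (Claisen) shift in which C2–C3 forms as C5–O breaks, turning C1 into the ketone and C4=C5 into the ring alkene. The closest known reaction type is the Claisen ring expansion of 2-methylene cyclic ethers that carry an alkenyl group on the other α-carbon, here helped by the electron-releasing benzyloxy group on the allyl terminus C3, a position at which donors accelerate the rearrangement. The ten-membered carbocycle C1–C10 is not closed end to end: it arises by two-carbon enlargement of the eight-membered oxocane through a bicyclic six-centre transition state, and no other ring is formed. The new stereocentre C3 is controlled by the C5 configuration (5S) together with the E enol ether geometry, which in the chair place the C3 alkoxy group pseudo-equatorial and expose only the face of C3 that leads to the 3S ether. The step needs the chair rather than the boat and the cis (Z) C4=C5 bond, and both are secured by the five-carbon tether C6–C10, which can span C5 and C1 only when C6 is pseudo-axial, the arrangement that gives the cis ring alkene. Neutral, base-washed conditions are used because both enol ethers of 35 are acid-labile.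

Step 20
Reactants: 36 cyclodecenone
Product: 37 C8 alcohol (36 without the triethylsilyl group)
Conditions: HF·pyridine, pyridine, THF, 0 °C
Reagents that add atoms: none
Why: Fluoride-mediated desilylation is fastest at the triethylsilyl ether, so the C8 hydroxyl should be freed while the secondary tert-butyldimethylsilyl and primary triisopropylsilyl ethers stay.

Step 21
Reactants: 37 C8 alcohol; 38 tiglic acid [(E)-2-methylbut-2-enoic acid]
Product: 40 C8 tiglate, via mixed anhydride 39 (not isolated)
Conditions: 38, 2,4,6-Cl3C6H2COCl, Et3N, toluene, rt; then 37, 4-(dimethylamino)pyridine, rt → 40 °C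
Reagents that add atoms: none
Why: Yamaguchi esterification transfers the tigloyl group to the hindered C8 hydroxyl without E/Z isomerisation, and any transannular C1 hemiketal should drain through the open hydroxy ketone because its tertiary hydroxyl is acylated far more slowly.

Step 22
Reactants: 40 C8 tiglate
Product: 41 C6,C12 diol
Conditions: HF·pyridine, THF, 0 °C → rt
Reagents that add atoms: none
Why: Prolonged fluoride treatment cleaves the remaining tert-butyldimethylsilyl and triisopropylsilyl ethers by Si–F bond formation and leaves the tiglate, the benzyl-type ether and the acetonide intact.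

Step 23
Reactants: 41 C6,C12 diol
Product: 44 α-methylene-γ-butyrolactone (O6–C12 lactone), via hydroxy enal 42 (not isolated), via lactol 43 (not isolated)
Conditions: TEMPO (cat.), PhI(OAc)2, CH2Cl2, rt
Reagents that add atoms: none
Why: Oxoammonium (TEMPO) oxidation selects the primary allylic C12 alcohol, the enal is trapped by the C6 hydroxyl as the five-membered lactol, and this is oxidised on to the lactone, whose trans ring fusion is already fixed by C6 and C7.

Step 24
Reactants: 44 lactone with C3 O-(4-methoxybenzyl)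
Product: 45 C3 alcohol (C9/C10 acetonide)
Conditions: DDQ, CH2Cl2/pH 7 buffer, 0 °C
Reagents that add atoms: none
Why: Oxidative cleavage of the 4-methoxybenzyl ether by DDQ (benzylic hydride abstraction, then hydrolysis of the oxocarbenium ion) frees the C3 hydroxyl under near-neutral conditions.

Step 25
Reactants: 45 C3 alcohol acetonide
Product: 46 target CNP0106709.2
Conditions: aq. HCl (1 M)/THF, 0 °C → rt
Reagents that add atoms: none
Why: Acid-catalysed hydrolysis of the isopropylidene ketal releases the C9 and C10 hydroxyls, and mild conditions are chosen to avoid tiglate migration to O9 and dehydration of the β-hydroxy ketone.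

**Compound list**

1 | (S)-5-(hydroxymethyl)oxolan-2-one | O=C1CC[C@@H](CO)O1 | starting material
2 | (S)-5-oxooxolane-2-carbaldehyde | O=C1CC[C@@H](C=O)O1 | intermediate
3 | methyl (Z)-2-methyl-3-[(2S)-5-oxooxolan-2-yl]prop-2-enoate | O=C1CC[C@@H](/C=C(/C)C(=O)OC)O1 | intermediate
4 | methyl (2S,3S)-2,3-dihydroxy-2-methyl-3-[(2S)-5-oxooxolan-2-yl]propanoate | O=C1CC[C@@H]([C@H](O)[C@](C)(O)C(=O)OC)O1 | intermediate
5 | methyl (4S,5S)-2,2,4-trimethyl-5-[(2S)-5-oxooxolan-2-yl]-1,3-dioxolane-4-carboxylate | O=C1CC[C@@H]([C@@H]2OC(C)(C)O[C@]2(C)C(=O)OC)O1 | intermediate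
6 | lithium enolate of 5 (C5–OLi, C5=C6; not isolated) | [Li]OC1=CC[C@@H]([C@@H]2OC(C)(C)O[C@]2(C)C(=O)OC)O1 | intermediate
7 | C6 phenylselenide of 5 (both C6 epimers; not isolated) | O=C1C([Se]c2ccccc2)C[C@@H]([C@@H]3OC(C)(C)O[C@]3(C)C(=O)OC)O1 | intermediate
8 | selenoxide of 7 (not isolated) | O=C1C([Se](=O)c2ccccc2)C[C@@H]([C@@H]3OC(C)(C)O[C@]3(C)C(=O)OC)O1 | intermediate
9 | methyl (4S,5S)-2,2,4-trimethyl-5-[(2S)-5-oxo-2,5-dihydrofuran-2-yl]-1,3-dioxolane-4-carboxylate | O=C1C=C[C@@H]([C@@H]2OC(C)(C)O[C@]2(C)C(=O)OC)O1 | intermediate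
10 | 2-bromoprop-2-en-1-ol | C=C(Br)CO | starting material
11 | [(2-bromoprop-2-en-1-yl)oxy]tri(propan-2-yl)silane | C=C(Br)CO[Si](C(C)C)(C(C)C)C(C)C | intermediate
12 | {3-[(triisopropylsilyl)oxy]prop-1-en-2-yl}lithium (not isolated) | [Li]C(=C)CO[Si](C(C)C)(C(C)C)C(C)C | intermediate
13 | lithium bis{3-[(triisopropylsilyl)oxy]prop-1-en-2-yl}cuprate (not isolated) | [Li+].C=C(CO[Si](C(C)C)(C(C)C)C(C)C)[Cu-]C(=C)CO[Si](C(C)C)(C(C)C)C(C)C | intermediate
14 | methyl (4S,5S)-2,2,4-trimethyl-5-[(2S,3R)-5-oxo-3-{3-[(triisopropylsilyl)oxy]prop-1-en-2-yl}oxolan-2-yl]-1,3-dioxolane-4-carboxylate (C7 trans to C8) | O=C1C[C@H](C(=C)CO[Si](C(C)C)(C(C)C)C(C)C)[C@@H]([C@@H]2OC(C)(C)O[C@]2(C)C(=O)OC)O1 | intermediate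
15 | potassium enolate of 14 (not isolated) | [K]OC1=C[C@H](C(=C)CO[Si](C(C)C)(C(C)C)C(C)C)[C@@H]([C@@H]2OC(C)(C)O[C@]2(C)C(=O)OC)O1 | intermediate
16 | α-hydroxy lactone: 14 with OH at C6, trans to the C7 substituent | O=C1[C@@H](O)[C@H](C(=C)CO[Si](C(C)C)(C(C)C)C(C)C)[C@@H]([C@@H]2OC(C)(C)O[C@]2(C)C(=O)OC)O1 | intermediate
17 | C6 tert-butyldimethylsilyl ether of 16 | O=C1[C@@H](O[Si](C)(C)C(C)(C)C)[C@H](C(=C)CO[Si](C(C)C)(C(C)C)C(C)C)[C@@H]([C@@H]2OC(C)(C)O[C@]2(C)C(=O)OC)O1 | intermediate
18 | open-chain C5 N-methoxy-N-methylamide with free C8–OH and C1 methyl ester (not isolated) | CON(C)C(=O)[C@@H](O[Si](C)(C)C(C)(C)C)[C@H](C(=C)CO[Si](C(C)C)(C(C)C)C(C)C)[C@H](O)[C@@H]1OC(C)(C)O[C@]1(C)C(=O)OC | intermediate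
19 | C5 N-methoxy-N-methylamide with O8 lactonised onto C1 (γ-lactone cis-fused to the acetonide) | CON(C)C(=O)[C@@H](O[Si](C)(C)C(C)(C)C)[C@H](C(=C)CO[Si](C(C)C)(C(C)C)C(C)C)[C@@H]1OC(=O)[C@@]2(C)OC(C)(C)O[C@@H]12 | intermediate
20 | lithium C1 carboxylate with free C8–OH (not isolated) | CON(C)C(=O)[C@@H](O[Si](C)(C)C(C)(C)C)[C@H](C(=C)CO[Si](C(C)C)(C(C)C)C(C)C)[C@H](O)[C@@H]1OC(C)(C)O[C@]1(C)C(=O)[O-].[Li+] | intermediate
21 | C8 triethylsilyl ether C1 triethylsilyl ester (not isolated) | CON(C)C(=O)[C@@H](O[Si](C)(C)C(C)(C)C)[C@H](C(=C)CO[Si](C(C)C)(C(C)C)C(C)C)[C@H](O[Si](CC)(CC)CC)[C@@H]1OC(C)(C)O[C@]1(C)C(=O)O[Si](CC)(CC)CC | intermediate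
22 | C8 triethylsilyl ether C1 carboxylic acid (C5 Weinreb amide) | CON(C)C(=O)[C@@H](O[Si](C)(C)C(C)(C)C)[C@H](C(=C)CO[Si](C(C)C)(C(C)C)C(C)C)[C@H](O[Si](CC)(CC)CC)[C@@H]1OC(C)(C)O[C@]1(C)C(=O)O | intermediate
23 | allyl ester of 22 | CON(C)C(=O)[C@@H](O[Si](C)(C)C(C)(C)C)[C@H](C(=C)CO[Si](C(C)C)(C(C)C)C(C)C)[C@H](O[Si](CC)(CC)CC)[C@@H]1OC(C)(C)O[C@]1(C)C(=O)OCC=C | intermediate
24 | C5 aldehyde (C6 OSiMe2t-Bu, C8 OSiEt3, C1 allyl ester) | O=C[C@@H](O[Si](C)(C)C(C)(C)C)[C@H](C(=C)CO[Si](C(C)C)(C(C)C)C(C)C)[C@H](O[Si](CC)(CC)CC)[C@@H]1OC(C)(C)O[C@]1(C)C(=O)OCC=C | intermediate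
25 | (4-methoxyphenyl)methanol | COc1ccc(CO)cc1 | starting material
26 | potassium (4-methoxyphenyl)methanolate (not isolated) | [K+].[O-]Cc1ccc(OC)cc1 | intermediate
27 | 1-({[(E)-1,2-dichloroethenyl]oxy}methyl)-4-methoxybenzene (not isolated) | Cl/C=C(/Cl)OCc1ccc(OC)cc1 | intermediate
28 | lithium [(4-methoxybenzyl)oxy]ethynide (not isolated) | [Li]C#COCc1ccc(OC)cc1 | intermediate
29 | 1-methoxy-4-[(prop-1-yn-1-yloxy)methyl]benzene | CC#COCc1ccc(OC)cc1 | intermediate
30 | dicyclohexyl{(Z)-1-[(4-methoxybenzyl)oxy]prop-1-en-2-yl}borane (not isolated) | C/C(=C\OCc1ccc(OC)cc1)B(C1CCCCC1)C1CCCCC1 | intermediate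
31 | ethyl{(E)-1-[(4-methoxybenzyl)oxy]prop-1-en-2-yl}zinc (not isolated) | CC[Zn]/C(C)=C/OCc1ccc(OC)cc1 | intermediate
32 | C5 carbinol with (E)-C4(CH3)=C3H–O-(4-methoxybenzyl) enol ether, C1 allyl ester | COc1ccc(CO/C=C(\C)[C@H](O)[C@@H](O[Si](C)(C)C(C)(C)C)[C@H](C(=C)CO[Si](C(C)C)(C(C)C)C(C)C)[C@H](O[Si](CC)(CC)CC)[C@@H]2OC(C)(C)O[C@]2(C)C(=O)OCC=C)cc1 | intermediate
33 | seco acid (C1 CO2H, C5 OH) | COc1ccc(CO/C=C(\C)[C@H](O)[C@@H](O[Si](C)(C)C(C)(C)C)[C@H](C(=C)CO[Si](C(C)C)(C(C)C)C(C)C)[C@H](O[Si](CC)(CC)CC)[C@@H]2OC(C)(C)O[C@]2(C)C(=O)O)cc1 | intermediate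
34 | eight-membered lactone (O5–C1) | O=C1[C@@](C)(OC2(C)C)[C@@H](O2)[C@@H](O[Si](CC)(CC)CC)[C@@H](C(=C)CO[Si](C(C)C)(C(C)C)C(C)C)[C@H](O[Si](C)(C)C(C)(C)C)[C@H](/C(C)=C/OCc3ccc(OC)cc3)O1 | intermediate
35 | 2-methyleneoxocane with (E)-enol ether on C5 (Claisen precursor) | C=C1[C@@](C)(OC2(C)C)[C@@H](O2)[C@@H](O[Si](CC)(CC)CC)[C@@H](C(=C)CO[Si](C(C)C)(C(C)C)C(C)C)[C@H](O[Si](C)(C)C(C)(C)C)[C@H](/C(C)=C/OCc3ccc(OC)cc3)O1 | intermediate
36 | protected cyclodec-4-en-1-one (Claisen product; 3S, cis C4=C5) | CC(C)(C)[Si](C)(C)O[C@@H]1/C=C(/C)[C@@H](OCc3ccc(OC)cc3)CC(=O)[C@@](C)(OC2(C)C)[C@@H](O2)[C@@H](O[Si](CC)(CC)CC)[C@H]1C(=C)CO[Si](C(C)C)(C(C)C)C(C)C | intermediate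
37 | C8 alcohol | CC(C)(C)[Si](C)(C)O[C@@H]1/C=C(/C)[C@@H](OCc3ccc(OC)cc3)CC(=O)[C@@](C)(OC2(C)C)[C@@H](O2)[C@@H](O)[C@H]1C(=C)CO[Si](C(C)C)(C(C)C)C(C)C | intermediate
38 | tiglic acid, (E)-2-methylbut-2-enoic acid | C/C=C(\C)C(=O)O | starting material
39 | (E)-2-methylbut-2-enoic 2,4,6-trichlorobenzoic anhydride (not isolated) | C/C=C(\C)C(=O)OC(=O)c1c(Cl)cc(Cl)cc1Cl | intermediate
40 | C8 tiglate | CC(C)(C)[Si](C)(C)O[C@@H]1/C=C(/C)[C@@H](OCc3ccc(OC)cc3)CC(=O)[C@@](C)(OC2(C)C)[C@@H](O2)[C@@H](OC(=O)/C(C)=C/C)[C@H]1C(=C)CO[Si](C(C)C)(C(C)C)C(C)C | intermediate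
41 | C6,C12 diol | O[C@@H]1/C=C(/C)[C@@H](OCc3ccc(OC)cc3)CC(=O)[C@@](C)(OC2(C)C)[C@@H](O2)[C@@H](OC(=O)/C(C)=C/C)[C@H]1C(=C)CO | intermediate
42 | C12 enal with free C6–OH (not isolated) | O[C@@H]1/C=C(/C)[C@@H](OCc3ccc(OC)cc3)CC(=O)[C@@](C)(OC2(C)C)[C@@H](O2)[C@@H](OC(=O)/C(C)=C/C)[C@H]1C(=C)C=O | intermediate
43 | C12 lactol, both anomers (not isolated) | C=C1C(O)O[C@@H]2/C=C(/C)[C@@H](OCc4ccc(OC)cc4)CC(=O)[C@@](C)(OC3(C)C)[C@@H](O3)[C@@H](OC(=O)/C(C)=C/C)[C@@H]12 | intermediate
44 | α-methylene-γ-butyrolactone with C3 O-(4-methoxybenzyl) and C9/C10 acetonide | C=C1C(=O)O[C@@H]2/C=C(/C)[C@@H](OCc4ccc(OC)cc4)CC(=O)[C@@](C)(OC3(C)C)[C@@H](O3)[C@@H](OC(=O)/C(C)=C/C)[C@@H]12 | intermediate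
45 | C3 alcohol, C9/C10 acetonide | C=C1C(=O)O[C@@H]2/C=C(/C)[C@@H](O)CC(=O)[C@@](C)(OC3(C)C)[C@@H](O3)[C@@H](OC(=O)/C(C)=C/C)[C@@H]12 | intermediate
46 | CNP0106709.2 | C=C1C(=O)O[C@@H]2/C=C(/C)[C@@H](O)CC(=O)[C@@](C)(O)[C@@H](O)[C@@H](OC(=O)/C(C)=C/C)[C@@H]12 | target

**Totals and risks**

Total step count: 25. Longest linear sequence: 23 steps (from 1 through steps 1–5, 7–13 and 15–25; steps 6 and 14 are side branches).

Steps most likely to fail:

Step 17. Ring closure between a hindered tertiary acid and a hindered allylic alcohol may be outrun by intermolecular acylation (dimers, oligomers) or by decay of the activated acid. The fallback sets out from 33 and replaces the nucleophile-catalysed mixed-anhydride acylation by a thiol-ester route. Acid 33 is converted with 2,2'-dipyridyl disulfide and PPh3 into the S-(pyridin-2-yl) thioester F1, which is isolated and then added slowly to warm toluene at high dilution (Corey–Nicolaou double activation). There the pyridine nitrogen takes the hydroxyl proton while the thioester carbonyl is attacked within the same hydrogen-bonded pair, so no external base or acyl-transfer catalyst is involved. The route is rejoined at lactone 34.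

Step 19. The thermal rearrangement may run partly through a boat or through a stepwise ionisation, giving the trans ring alkene or the C3 epimer, or the enol ethers may decompose before the shift takes place. The fallback sets out from 35 and uses the aluminium-promoted variant of the same rearrangement. Treatment with i-Bu3Al in CH2Cl2 from −78 °C upwards should induce the charge-accelerated [3,3] shift at low temperature and reduce the aluminium-bound ketone in situ by β-hydride transfer to the ring-expanded C1 carbinol F2 (epimers at C1). Dess–Martin oxidation of F2 then returns the route to ketone 36.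

Step 21. Once the C8 hydroxyl is free it may add across the ring to the C1 ketone, and the resulting hemiketal could stall acylation or divert it to the hemiketal oxygen. The fallback sets out from 35 and moves the ester forward, before the ketone exists. The triethylsilyl ether of 35 is removed with Bu4NF in THF at −20 °C (basic conditions that the enol ethers tolerate) to give the C8 alcohol F3. F3 is acylated with mixed anhydride 39 and 4-(dimethylamino)pyridine to the tiglate F4. Heating F4 under the conditions of step 19 should then give the ring-expanded ketone with the ester already in place, and the route is rejoined at 40.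

**Further compounds**

F1 | step 17 | S-(pyridin-2-yl) thioester of seco acid 33 | COc1ccc(CO/C=C(\C)[C@H](O)[C@@H](O[Si](C)(C)C(C)(C)C)[C@H](C(=C)CO[Si](C(C)C)(C(C)C)C(C)C)[C@H](O[Si](CC)(CC)CC)[C@@H]2OC(C)(C)O[C@]2(C)C(=O)Sc3ccccn3)cc1
F2 | step 19 | ring-expanded C1 carbinol (36 with CH–OH at C1, both C1 epimers) | CC(C)(C)[Si](C)(C)O[C@@H]1/C=C(/C)[C@@H](OCc3ccc(OC)cc3)CC(O)[C@@](C)(OC2(C)C)[C@@H](O2)[C@@H](O[Si](CC)(CC)CC)[C@H]1C(=C)CO[Si](C(C)C)(C(C)C)C(C)C
F3 | step 21 | 2-methyleneoxocane with free C8–OH (35 without the triethylsilyl group) | C=C1[C@@](C)(OC2(C)C)[C@@H](O2)[C@@H](O)[C@@H](C(=C)CO[Si](C(C)C)(C(C)C)C(C)C)[C@H](O[Si](C)(C)C(C)(C)C)[C@H](/C(C)=C/OCc3ccc(OC)cc3)O1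
F4 | step 21 | 2-methyleneoxocane C8 tiglate | C=C1[C@@](C)(OC2(C)C)[C@@H](O2)[C@@H](OC(=O)/C(C)=C/C)[C@@H](C(=C)CO[Si](C(C)C)(C(C)C)C(C)C)[C@H](O[Si](C)(C)C(C)(C)C)[C@H](/C(C)=C/OCc3ccc(OC)cc3)O1
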